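Target ⇐ double acetylation of the 1,6-diol ⇐ inversion at C6 (MnO2 oxidation, then Luche reduction from the convex face) of a 6-epi bicyclic lactone; the C6 oxygen is set epimeric on purpose, because as a silyl ether it is expected to steer the key step from the opposite face (sesquiterpene numbering: C1 chain terminus, C4 side-chain stereocentre, C5=C10 ring alkene, C6 acetoxy carbon, C7/C8 ring fusion, C9 ring CH2, C11/C12/C13 lactone α-carbon, carbonyl carbon and methylene carbon, C14 ring methyl).
Key disconnection, both rings at once: cyclohexene ring A (C5–C6–C7–C8–C9–C10) and α-methylene-γ-butyrolactone ring B (O–C8–C7–C11–C12) ⇐ acyclic (Z)-allenyl aldehyde + CO by a Ru3(CO)12-catalysed hetero-Pauson–Khand cyclocarbonylation that forms C7–C8 and C11–C12 (and C12–O) and creates the cis ring fusion.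
Feature that makes this possible: the unit C13H2=C11(–C7)–C12(=O)–O–C8 of ring B is a terminal allene (C7=C11=C13) plus an aldehyde (C8=O) plus CO, and the tetrasubstituted C5=C10 alkene of ring A, once Z, holds the allenyl carbinol carbon C6 and the C9–C8 aldehyde arm cis, so that C7 and C8 can meet in a six-membered closure.
Allenyl aldehyde ⇐ ynone (CBS reduction sets C6; LiAlH4 turns the 4-alkoxybut-2-yn-1-ol into the terminal allene) ⇐ opening of an α,β-unsaturated δ-lactone with a lithium acetylide; this lactone is a temporary ring whose only task is to fix the Z geometry of C5=C10.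
δ-Lactone ⇐ (S)-citronellic acid (C1–C6, C15, the C4 stereocentre) + a 4-silyloxybutan-2-one (C8–C10, C14) by dianion aldol, lactonization and dehydration; order of ring formation: temporary dihydropyranone (step 5, opened in step 6), then rings A and B together (step 11).

Key step: step 11

Remark: TBDPS = tert-butyldiphenylsilyl, TBS = tert-butyldimethylsilyl, TES = triethylsilyl, THP-oxy = oxan-2-yloxy; the THP acetal carbon is a mixture and is lost in step 8.
Remark: the CIP descriptor of ring-fusion carbon C3a (= C7) switches between R and S with the group on O4 (H versus silyl or acetyl) by the priority rules alone; the geometry at C7 and C8 is the same in compounds 21 to 25.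

Step 1
Reactants: 1 (S)-citronellic acid [(3S)-3,7-dimethyloct-6-enoic acid]
Product: 3 (3S)-6-hydroxy-3-methylhexanoic acid, via ozonide 2 (not isolated)
Conditions: O3, CH2Cl2, −78 °C; then NaBH4, MeOH, −78 °C → rt; aq. HCl to pH 3
Reagents that add atoms: ozone, [O-][O+]=O
Why: Ozonolysis of the electron-rich trisubstituted alkene and borohydride reduction of the ozonide give the primary alcohol (future C1–OH); the C3 stereocentre (future C4) is not touched and no new stereocentre is formed.

Step 2
Reactants: 3 (3S)-6-hydroxy-3-methylhexanoic acid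
Product: 5 (3S)-6-(TBDPS-oxy)-3-methylhexanoic acid, via bis-silylated ester 4 (not isolated)
Conditions: TBDPSCl (2.3 equiv), imidazole, DMF, rt; then K2CO3, MeOH/THF/H2O, rt; citric acid to pH 4
Reagents that add atoms: tert-butyl(chloro)diphenylsilane, CC(C)(C)[Si](Cl)(c1ccccc1)c1ccccc1
Why: Silylation of alcohol and acid followed by mild basic hydrolysis of the labile silyl ester leaves the robust TBDPS ether, which should survive the enolate, acid, hydride and organolithium steps up to step 12.

Step 3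
Reactants: 6 4-hydroxybutan-2-one
Product: 7 4-(TBS-oxy)butan-2-one
Conditions: TBSCl, imidazole, CH2Cl2, 0 °C → rt
Reagents that add atoms: tert-butyl(chloro)dimethylsilane, CC(C)(C)[Si](C)(C)Cl
Why: Standard silyl ether formation masks the hydroxyl so that it cannot quench the dianion in step 4.

Step 4
Reactants: 5 (3S)-6-(TBDPS-oxy)-3-methylhexanoic acid; 7 4-(TBS-oxy)butan-2-one
Product: 9 5-(TBS-oxy)-2-[(2S)-5-(TBDPS-oxy)pentan-2-yl]-3-hydroxy-3-methylpentanoic acid (diastereomer mixture at C2/C3), via dilithium dianion 8 (not isolated)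
Conditions: LiN(i-Pr)2 (2.2 equiv), THF, −78 → 0 °C; then 7, −78 °C; aq. NH4Cl
Reagents that add atoms: none
Why: Ivanov-type aldol addition of the carboxylic acid dianion to the methyl ketone joins C5 to C10 faster than the ketone is enolized at −78 °C; the two new stereocentres (C5, C10) form as a mixture that is erased by the dehydration in step 5.

Step 5
Reactants: 9 aldol adduct
Product: 12 4-methyl-3-[(2S)-5-(TBDPS-oxy)pentan-2-yl]-5,6-dihydro-2H-pyran-2-one, via dihydroxy acid 10 (not isolated), via hydroxy lactone 11 (not isolated)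
Conditions: CSA (cat.), MeOH, rt; then solvent switch, TsOH·H2O (cat.), toluene, 90 °C
Reagents that add atoms: none
Why: Acid methanolysis cleaves the primary TBS ether but not the TBDPS ether, the δ-hydroxy acid lactonizes, and E1 dehydration of the tertiary β-hydroxy lactone under equilibrating acid should give the conjugated tetrasubstituted alkene (anhydromevalonolactone-type dehydration); the six-membered ring forces C6 and C9 cis on C5=C10, so the alkene geometry needed in step 11 is fixed here.

Step 6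
Reactants: 12 unsaturated δ-lactone; 13 2-(prop-2-yn-1-yloxy)oxane
Product: 15 (5Z)-8-hydroxy-6-methyl-1-(THP-oxy)-5-[(2S)-5-(TBDPS-oxy)pentan-2-yl]oct-5-en-2-yn-4-one, via lactol 14 (not isolated)
Conditions: 13, n-BuLi, THF, −78 °C; then 12, −78 → −40 °C; AcOH/THF quench at −78 °C
Reagents that add atoms: none
Why: 1,2-Addition of the lithium acetylide to the lactone carbonyl stops at the tetrahedral adduct, which on cold quench gives lactol 14 and opens to the cross-conjugated hydroxy ynone (single addition, the usual outcome of acetylide plus lactone); the Z geometry of C5=C10 is carried over from the ring.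

Step 7
Reactants: 15 hydroxy ynone
Product: 16 (4S,5Z)-6-methyl-1-(THP-oxy)-5-[(2S)-5-(TBDPS-oxy)pentan-2-yl]oct-5-en-2-yne-4,8-diol
Conditions: (R)-2-methyl-CBS-oxazaborolidine (0.5 equiv), BH3·SMe2 (2.5 equiv), THF, −40 °C; MeOH quench
Reagents that add atoms: none
Why: Corey–Bakshi–Shibata reduction: with the bulky tetrasubstituted alkenyl group as the large and the slim alkynyl group as the small substituent, the (R)-catalyst should deliver hydride to the face that gives the (4S)-carbinol (C6, set epimeric to the target on purpose); the excess borane also takes up the free primary hydroxyl, which is released again on quench.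

Step 8
Reactants: 16 (4S)-propargylic diol
Product: 17 (3Z,5S)-3-methyl-4-[(2S)-5-(TBDPS-oxy)pentan-2-yl]octa-3,6,7-triene-1,5-diol
Conditions: LiAlH4 (3 equiv), Et2O, 0 °C → reflux; aq. KNaC4H4O6 work-up
Reagents that add atoms: none
Why: Alkoxide-directed trans-hydroalumination places hydride on C7 and aluminium on C11, and β-elimination of the THP-oxy group (formal SN2′ reduction of a 4-alkoxybut-2-yn-1-ol) gives the terminal allene; the C6 stereocentre and the TBDPS ether are not affected.

Step 9
Reactants: 17 allenyl diol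
Product: 18 (3Z,5S)-3-methyl-4-[(2S)-5-(TBDPS-oxy)pentan-2-yl]-1,5-bis(TES-oxy)octa-3,6,7-triene
Conditions: TESOTf (2.5 equiv), 2,6-lutidine, CH2Cl2, −78 → 0 °C
Reagents that add atoms: triethylsilyl trifluoromethanesulfonate, CC[Si](CC)(CC)OS(=O)(=O)C(F)(F)F
Why: The reactive silyl triflate caps the hindered, doubly allylic C6 alcohol and turns the primary alcohol into a silyl ether that can be oxidized directly in step 10.

Step 10
Reactants: 18 bis(TES) ether
Product: 20 (3Z,5S)-3-methyl-4-[(2S)-5-(TBDPS-oxy)pentan-2-yl]-5-(TES-oxy)octa-3,6,7-trienal, via alkoxysulfonium chloride 19 (not isolated)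
Conditions: (COCl)2, DMSO, CH2Cl2, −78 → −40 °C; then i-Pr2NEt, −78 °C; cold pH 7 buffer; used at once
Reagents that add atoms: none
Why: Under Swern conditions the activated sulfonium reagent cleaves only the unhindered primary TES ether to alkoxysulfonium salt 19, which the base converts to the aldehyde, while the secondary TES ether and the TBDPS ether remain; the hindered amine at −78 °C and a cold neutral work-up should keep the β,γ-unsaturated aldehyde from moving into conjugation.

Step 11
Reactants: 20 (Z)-allenyl aldehyde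
Product: 21 (3aR,4S,7aR)-6-methyl-3-methylidene-5-[(2S)-5-(TBDPS-oxy)pentan-2-yl]-4-(TES-oxy)-3a,4,7,7a-tetrahydro-1-benzofuran-2(3H)-one
Conditions: Ru3(CO)12 (5 mol %), CO (15 atm), 1,4-dioxane, 120 °C
Reagents that add atoms: carbon monoxide, [C-]#[O+]
Why: Hetero-Pauson–Khand [2+2+1] cyclocarbonylation, the known Ru3(CO)12-catalysed reaction of allenyl aldehydes: zerovalent ruthenium binds the aldehyde C=O and the internal C7=C11 π bond of the allene, oxidative cyclization on the metal forms C7–C8, CO insertion into the resulting Ru–C11 bond forms C11–C12, and C–O reductive elimination releases the lactone. Ring A closes by 6-exo attack of C7 on the aldehyde carbon, made easy by the (Z)-C5=C10 alkene that holds C6 and C9 cis; ring B closes as the five-membered ring of the [2+2+1] event, with C11=C13 left exocyclic. C7 and C8 are created together and must be cis, because both new bonds belong to one metallacycle formed on a single face. Their absolute sense is relayed from C6: allylic 1,2-strain with the branched C5 substituent should hold the OTES group pseudoaxial, and the metallacycle should form on the opposite face, which also avoids a syn-diaxial contact between the silyloxy oxygen and the metal-bound aldehyde oxygen, giving the (6S,7R,8R) isomer. The step needs chemoselectivity for the internal allene π bond (secured by the four-atom tether, which allows only the six-membered closure) and diastereofacial selectivity (secured by the C6 silyl ether); CO pressure should suppress decarbonylation and isomerization of the β,γ-unsaturated aldehyde.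

Step 12
Reactants: 21 bis-silylated bicyclic lactone
Product: 22 (3aS,4S,7aR)-4-hydroxy-5-[(2S)-5-hydroxypentan-2-yl]-6-methyl-3-methylidene-3a,4,7,7a-tetrahydro-1-benzofuran-2(3H)-one
Conditions: HF·pyridine, pyridine, THF, 0 °C → rt
Reagents that add atoms: none
Why: Fluoride cleaves both silyl ethers under buffered, weakly acidic conditions, which the base-sensitive α-methylene lactone tolerates.

Step 13
Reactants: 22 6-epi diol
Product: 23 (3aR,7aR)-5-[(2S)-5-hydroxypentan-2-yl]-6-methyl-3-methylidene-3,3a,7,7a-tetrahydro-1-benzofuran-2,4-dione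
Conditions: MnO2 (activated, excess), CH2Cl2, rt
Reagents that add atoms: none
Why: MnO2 oxidizes only the allylic C6 alcohol and leaves the saturated primary alcohol; the neutral heterogeneous medium should not enolize C7.

Step 14
Reactants: 23 keto lactone
Product: 24 (3aS,4R,7aR)-4-hydroxy-5-[(2S)-5-hydroxypentan-2-yl]-6-methyl-3-methylidene-3a,4,7,7a-tetrahydro-1-benzofuran-2(3H)-one
Conditions: NaBH4, CeCl3·7H2O, MeOH, −78 °C
Reagents that add atoms: none
Why: Luche reduction (1,2-addition to the enone, expected to be faster than conjugate reduction of the methylene lactone at −78 °C): hydride should attack C6 from the convex face, anti to the C7–C11 bond and the lactone ring, so the hydroxyl ends cis to the lactone (6R) as the target requires.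

Step 15
Reactants: 24 (6R)-diol
Product: 25 1,6-O,O-diacetylbritannilactone
Conditions: Ac2O, pyridine, DMAP (cat.), CH2Cl2, 0 °C → rt
Reagents that add atoms: acetic anhydride, CC(=O)OC(C)=O
Why: DMAP-catalysed acetylation esterifies the primary C1 and the secondary C6 hydroxyls; no stereocentre is involved.

Compound list
1 | (S)-citronellic acid, (3S)-3,7-dimethyloct-6-enoic acid | OC(=O)C[C@@H](C)CCC=C(C)C | starting material
2 | (3S)-5-(5,5-dimethyl-1,2,4-trioxolan-3-yl)-3-methylpentanoic acid (ozonide, mixture at the ring carbon) | OC(=O)C[C@@H](C)CCC1OOC(C)(C)O1 | intermediate (not isolated)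
3 | (3S)-6-hydroxy-3-methylhexanoic acid | OC(=O)C[C@@H](C)CCCO | intermediate
4 | tert-butyldiphenylsilyl (3S)-6-[(tert-butyldiphenylsilyl)oxy]-3-methylhexanoate | CC(C)(C)[Si](c1ccccc1)(c1ccccc1)OC(=O)C[C@@H](C)CCCO[Si](c1ccccc1)(c1ccccc1)C(C)(C)C | intermediate (not isolated)
5 | (3S)-6-[(tert-butyldiphenylsilyl)oxy]-3-methylhexanoic acid | OC(=O)C[C@@H](C)CCCO[Si](c1ccccc1)(c1ccccc1)C(C)(C)C | intermediate
6 | 4-hydroxybutan-2-one | CC(=O)CCO | starting material
7 | 4-[(tert-butyldimethylsilyl)oxy]butan-2-one | CC(=O)CCO[Si](C)(C)C(C)(C)C | intermediate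
8 | dilithium enediolate (dianion) of acid 5 | [Li]OC(O[Li])=C[C@@H](C)CCCO[Si](c1ccccc1)(c1ccccc1)C(C)(C)C | intermediate (not isolated)
9 | 5-[(tert-butyldimethylsilyl)oxy]-2-[(2S)-5-[(tert-butyldiphenylsilyl)oxy]pentan-2-yl]-3-hydroxy-3-methylpentanoic acid (mixture at C2/C3) | OC(=O)C([C@@H](C)CCCO[Si](c1ccccc1)(c1ccccc1)C(C)(C)C)C(C)(O)CCO[Si](C)(C)C(C)(C)C | intermediate
10 | 2-[(2S)-5-[(tert-butyldiphenylsilyl)oxy]pentan-2-yl]-3,5-dihydroxy-3-methylpentanoic acid (mixture at C2/C3) | OC(=O)C([C@@H](C)CCCO[Si](c1ccccc1)(c1ccccc1)C(C)(C)C)C(C)(O)CCO | intermediate (not isolated)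
11 | 3-[(2S)-5-[(tert-butyldiphenylsilyl)oxy]pentan-2-yl]-4-hydroxy-4-methyloxan-2-one (mixture at C3/C4) | O=C1OCCC(C)(O)C1[C@@H](C)CCCO[Si](c1ccccc1)(c1ccccc1)C(C)(C)C | intermediate (not isolated)
12 | 3-[(2S)-5-[(tert-butyldiphenylsilyl)oxy]pentan-2-yl]-4-methyl-5,6-dihydro-2H-pyran-2-one | O=C1OCCC(C)=C1[C@@H](C)CCCO[Si](c1ccccc1)(c1ccccc1)C(C)(C)C | intermediate
13 | 2-(prop-2-yn-1-yloxy)oxane (propargyl THP ether) | C#CCOC1CCCCO1 | starting material
14 | 3-[(2S)-5-[(tert-butyldiphenylsilyl)oxy]pentan-2-yl]-4-methyl-2-[3-(oxan-2-yloxy)prop-1-yn-1-yl]-5,6-dihydro-2H-pyran-2-ol (lactol) | OC1(C#CCOC2CCCCO2)OCCC(C)=C1[C@@H](C)CCCO[Si](c1ccccc1)(c1ccccc1)C(C)(C)C | intermediate (not isolated)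
15 | (5Z)-5-[(2S)-5-[(tert-butyldiphenylsilyl)oxy]pentan-2-yl]-8-hydroxy-6-methyl-1-(oxan-2-yloxy)oct-5-en-2-yn-4-one | OCC/C(C)=C(\C(=O)C#CCOC1CCCCO1)[C@@H](C)CCCO[Si](c1ccccc1)(c1ccccc1)C(C)(C)C | intermediate
16 | (4S,5Z)-5-[(2S)-5-[(tert-butyldiphenylsilyl)oxy]pentan-2-yl]-6-methyl-1-(oxan-2-yloxy)oct-5-en-2-yne-4,8-diol | OCC/C(C)=C(\[C@@H](O)C#CCOC1CCCCO1)[C@@H](C)CCCO[Si](c1ccccc1)(c1ccccc1)C(C)(C)C | intermediate
17 | (3Z,5S)-4-[(2S)-5-[(tert-butyldiphenylsilyl)oxy]pentan-2-yl]-3-methylocta-3,6,7-triene-1,5-diol | OCC/C(C)=C(\[C@@H](O)C=C=C)[C@@H](C)CCCO[Si](c1ccccc1)(c1ccccc1)C(C)(C)C | intermediate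
18 | (3Z,5S)-4-[(2S)-5-[(tert-butyldiphenylsilyl)oxy]pentan-2-yl]-3-methyl-1,5-bis[(triethylsilyl)oxy]octa-3,6,7-triene | CC[Si](CC)(CC)OCC/C(C)=C(\[C@@H](O[Si](CC)(CC)CC)C=C=C)[C@@H](C)CCCO[Si](c1ccccc1)(c1ccccc1)C(C)(C)C | intermediate
19 | dimethyl{[(3Z,5S)-4-[(2S)-5-[(tert-butyldiphenylsilyl)oxy]pentan-2-yl]-3-methyl-5-[(triethylsilyl)oxy]octa-3,6,7-trien-1-yl]oxy}sulfonium chloride | C[S+](C)OCC/C(C)=C(\[C@@H](O[Si](CC)(CC)CC)C=C=C)[C@@H](C)CCCO[Si](c1ccccc1)(c1ccccc1)C(C)(C)C.[Cl-] | intermediate (not isolated)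
20 | (3Z,5S)-4-[(2S)-5-[(tert-butyldiphenylsilyl)oxy]pentan-2-yl]-3-methyl-5-[(triethylsilyl)oxy]octa-3,6,7-trienal | O=CC/C(C)=C(\[C@@H](O[Si](CC)(CC)CC)C=C=C)[C@@H](C)CCCO[Si](c1ccccc1)(c1ccccc1)C(C)(C)C | intermediate
21 | (3aR,4S,7aR)-5-[(2S)-5-[(tert-butyldiphenylsilyl)oxy]pentan-2-yl]-6-methyl-3-methylidene-4-[(triethylsilyl)oxy]-3a,4,7,7a-tetrahydro-1-benzofuran-2(3H)-one | C=C1C(=O)O[C@@H]2CC(C)=C([C@@H](C)CCCO[Si](c3ccccc3)(c3ccccc3)C(C)(C)C)[C@@H](O[Si](CC)(CC)CC)[C@H]12 | intermediate
22 | (3aS,4S,7aR)-4-hydroxy-5-[(2S)-5-hydroxypentan-2-yl]-6-methyl-3-methylidene-3a,4,7,7a-tetrahydro-1-benzofuran-2(3H)-one (6-epi diol) | C=C1C(=O)O[C@@H]2CC(C)=C([C@@H](C)CCCO)[C@@H](O)[C@H]12 | intermediate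
23 | (3aR,7aR)-5-[(2S)-5-hydroxypentan-2-yl]-6-methyl-3-methylidene-3,3a,7,7a-tetrahydro-1-benzofuran-2,4-dione | C=C1C(=O)O[C@@H]2CC(C)=C([C@@H](C)CCCO)C(=O)[C@H]12 | intermediate
24 | (3aS,4R,7aR)-4-hydroxy-5-[(2S)-5-hydroxypentan-2-yl]-6-methyl-3-methylidene-3a,4,7,7a-tetrahydro-1-benzofuran-2(3H)-one | C=C1C(=O)O[C@@H]2CC(C)=C([C@@H](C)CCCO)[C@H](O)[C@H]12 | intermediate
25 | 1,6-O,O-diacetylbritannilactone, (3aR,4R,7aR)-4-(acetyloxy)-5-[(2S)-5-(acetyloxy)pentan-2-yl]-6-methyl-3-methylidene-3a,4,7,7a-tetrahydro-1-benzofuran-2(3H)-one | C=C1C(=O)O[C@@H]2CC(C)=C([C@@H](C)CCCOC(C)=O)[C@H](OC(C)=O)[C@H]12 | target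

Total step count: 15. Longest linear sequence: 14 steps (steps 1, 2 and 4 to 15, from 1 to 25); step 3 is a one-step branch.

Steps most likely to fail

Step 11 (key step). The facial selectivity of metallacycle formation relative to the C6 silyl ether may turn out low or opposite to the predicted anti sense, for example through a syn-directing contact between the silyloxy oxygen and the metal. That would deliver the ring fusion in the mirror-image sense and make the later C6 inversion useless. The fallback runs the sequence in the 6R series, so that syn induction gives the all-cis lactone directly. It sets out from ynone 15: reduction with the enantiomeric (S)-2-methyl-CBS-oxazaborolidine and BH3·SMe2 gives the (4R)-propargylic diol F1, LiAlH4 gives the (5R)-allenyl diol F2, and TESOTf/2,6-lutidine gives the bis(TES) ether F3. Swern conditions then give, through the alkoxysulfonium chloride F4, the (5R)-aldehyde F5. Cyclocarbonylation as in step 11 gives the all-cis (3aR,4R,7aR)-silyl lactone F6, and HF·pyridine converts it into diol 24, where the route is rejoined; steps 13 and 14 are then not needed.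

Step 14. Borohydride may reduce the α-methylene lactone in a conjugate sense, or C7 of keto lactone 23 (flanked by the ketone and the methylene lactone) may enolize, with epimerization or migration of the exocyclic alkene into the ring before the ketone is reduced. The fallback avoids the ketone and inverts C6 by substitution. It sets out from the 6-epi diol 22: a Mitsunobu reaction with AcOH (PPh3, DIAD, THF, 0 °C → rt, excess reagents) esterifies the primary C1 hydroxyl and displaces the activated C6 hydroxyl by acetate with inversion (SN2; the SN2′ position C10 is fully substituted). This gives the target 25 directly, where the route ends; steps 13 to 15 are bypassed.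

Step 7. Enantioface discrimination may be poor, because the borane-bound primary hydroxyl can deliver hydride intramolecularly and the lactol form 14 keeps part of the ketone away from the catalyst. The fallback caps the hydroxyl before the reduction. It sets out from hydroxy ynone 15: TESCl/imidazole gives the primary TES ether F7, which is locked in the open ketone form. CBS reduction with the (R)-catalyst then gives the (4S)-propargylic alcohol F8, LiAlH4 in Et2O gives the allenyl alcohol F9, and TESOTf/2,6-lutidine silylates the C6 hydroxyl to give bis(TES) ether 18, where the route is rejoined.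

Further compounds
F1 | step 11 | (4R,5Z)-5-[(2S)-5-[(tert-butyldiphenylsilyl)oxy]pentan-2-yl]-6-methyl-1-(oxan-2-yloxy)oct-5-en-2-yne-4,8-diol | OCC/C(C)=C(\[C@H](O)C#CCOC1CCCCO1)[C@@H](C)CCCO[Si](c1ccccc1)(c1ccccc1)C(C)(C)C
F2 | step 11 | (3Z,5R)-4-[(2S)-5-[(tert-butyldiphenylsilyl)oxy]pentan-2-yl]-3-methylocta-3,6,7-triene-1,5-diol | OCC/C(C)=C(\[C@H](O)C=C=C)[C@@H](C)CCCO[Si](c1ccccc1)(c1ccccc1)C(C)(C)C
F3 | step 11 | (3Z,5R)-4-[(2S)-5-[(tert-butyldiphenylsilyl)oxy]pentan-2-yl]-3-methyl-1,5-bis[(triethylsilyl)oxy]octa-3,6,7-triene | CC[Si](CC)(CC)OCC/C(C)=C(\[C@H](O[Si](CC)(CC)CC)C=C=C)[C@@H](C)CCCO[Si](c1ccccc1)(c1ccccc1)C(C)(C)C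
F4 | step 11 | dimethyl{[(3Z,5R)-4-[(2S)-5-[(tert-butyldiphenylsilyl)oxy]pentan-2-yl]-3-methyl-5-[(triethylsilyl)oxy]octa-3,6,7-trien-1-yl]oxy}sulfonium chloride | C[S+](C)OCC/C(C)=C(\[C@H](O[Si](CC)(CC)CC)C=C=C)[C@@H](C)CCCO[Si](c1ccccc1)(c1ccccc1)C(C)(C)C.[Cl-]
F5 | step 11 | (3Z,5R)-4-[(2S)-5-[(tert-butyldiphenylsilyl)oxy]pentan-2-yl]-3-methyl-5-[(triethylsilyl)oxy]octa-3,6,7-trienal | O=CC/C(C)=C(\[C@H](O[Si](CC)(CC)CC)C=C=C)[C@@H](C)CCCO[Si](c1ccccc1)(c1ccccc1)C(C)(C)C
F6 | step 11 | (3aR,4R,7aR)-5-[(2S)-5-[(tert-butyldiphenylsilyl)oxy]pentan-2-yl]-6-methyl-3-methylidene-4-[(triethylsilyl)oxy]-3a,4,7,7a-tetrahydro-1-benzofuran-2(3H)-one | C=C1C(=O)O[C@@H]2CC(C)=C([C@@H](C)CCCO[Si](c3ccccc3)(c3ccccc3)C(C)(C)C)[C@H](O[Si](CC)(CC)CC)[C@H]12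
F0 | step 14 | none | none
F7 | step 7 | (5Z)-5-[(2S)-5-[(tert-butyldiphenylsilyl)oxy]pentan-2-yl]-6-methyl-1-(oxan-2-yloxy)-8-[(triethylsilyl)oxy]oct-5-en-2-yn-4-one | CC[Si](CC)(CC)OCC/C(C)=C(\C(=O)C#CCOC1CCCCO1)[C@@H](C)CCCO[Si](c1ccccc1)(c1ccccc1)C(C)(C)C
F8 | step 7 | (4S,5Z)-5-[(2S)-5-[(tert-butyldiphenylsilyl)oxy]pentan-2-yl]-6-methyl-1-(oxan-2-yloxy)-8-[(triethylsilyl)oxy]oct-5-en-2-yn-4-ol | CC[Si](CC)(CC)OCC/C(C)=C(\[C@@H](O)C#CCOC1CCCCO1)[C@@H](C)CCCO[Si](c1ccccc1)(c1ccccc1)C(C)(C)C
F9 | step 7 | (4S,5Z)-5-[(2S)-5-[(tert-butyldiphenylsilyl)oxy]pentan-2-yl]-6-methyl-8-[(triethylsilyl)oxy]octa-1,2,5-trien-4-ol | CC[Si](CC)(CC)OCC/C(C)=C(\[C@@H](O)C=C=C)[C@@H](C)CCCO[Si](c1ccccc1)(c1ccccc1)C(C)(C)C
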